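Locants: unit 1 is the apigenin half (C2–C8a, C1'–C6'). Unit 2 is the 7''-O-methyl half (C2''–C8a'', C1'''–C6'''). The halves meet at C3'–C8''.
Enabling feature: ring A of unit 2 carries three unlike oxygens (O1'' on C8a'', OMe on C7'', OH on C5'') around the aryl-bearing C8''. Its C8''–C7''(OMe) edge is therefore an aryl methoxyalkyne, and its C8a''–C4a''–C5''(O)–C6'' arc is 3-ethoxycyclobutenone.
Cuts, in retrosynthetic order: O1''–C2'', C3''–C4'' and C4''–C4a'' (ring C of unit 2); C8''–C8a'', C6''–C7'' and C4a''–C8a'' (ring A of unit 2); C3'–C8'' as an sp2–sp bond; O1–C2 and C2–C3 (ring C of unit 1).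
Forward order: ring C of unit 1 closes first, the alkyne is attached, ring A of unit 2 is grown on it, and ring C of unit 2 closes last. Rings A and B of unit 1 and ring B of unit 2 are bought.
Stereochemistry: the target has no stereocentre and its biaryl axis is drawn without configuration, so nothing has to be controlled.

Key step: step 7

Assumption: the C3'–C8'' axis is treated as configurationally undefined, and the sp3 centres of 15 and 23 are carried as racemates because both are erased later.

Step 1
Reactants: 1 methyl 4-hydroxy-3-iodobenzoate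
Product: 2 methyl 4-(benzyloxy)-3-iodobenzoate
Conditions: BnBr (1.2 equiv), K2CO3, DMF, rt
Reagents that add atoms: benzyl bromide, BrCc1ccccc1
Why: Williamson etherification of an acidic ortho-iodophenol with a primary benzylic halide is a plain SN2 reaction that leaves the ester and the iodide untouched.

Step 2
Reactants: 2 methyl 4-(benzyloxy)-3-iodobenzoate
Product: 3 4-(benzyloxy)-3-iodobenzoic acid
Conditions: LiOH, THF/MeOH/H2O, 50 °C; then aq. HCl
Reagents that add atoms: lithium hydroxide, [Li+].[OH-]
Why: Saponification of an unhindered methyl benzoate by acyl-oxygen cleavage is routine, and neither the aryl iodide nor the benzyl ether responds to aqueous base.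

Step 3
Reactants: 4 2',4',6'-trihydroxyacetophenone
Product: 5 2',4'-bis(benzyloxy)-6'-hydroxyacetophenone
Conditions: BnBr (2.1 equiv), K2CO3, DMF, rt → 50 °C
Reagents that add atoms: benzyl bromide, BrCc1ccccc1
Why: Williamson etherification stops at the diether because the last ortho hydroxyl is held in a hydrogen bond to the acetyl carbonyl and is the least nucleophilic of the three.

Step 4
Reactants: 3 4-(benzyloxy)-3-iodobenzoic acid; 5 2',4'-bis(benzyloxy)-6'-hydroxyacetophenone
Product: 7 1-[2,4-bis(benzyloxy)-6-hydroxyphenyl]-3-[4-(benzyloxy)-3-iodophenyl]propane-1,3-dione, via acid chloride 6 (not isolated)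
Conditions: 3, (COCl)2, DMF (cat.), CH2Cl2, rt, evaporate; 5, LiN(SiMe3)2 (3.2 equiv), THF, −78 → −10 °C, then 6, −78 °C → rt; aq. HCl
Reagents that add atoms: none
Why: Crossed Claisen C-aroylation of the doubly lithiated o-hydroxyacetophenone by an aroyl chloride is the one-flask form of the Baker–Venkataraman sequence, since any O-aroyl ester formed first is carried to the same diketone by acyl shift under the excess base.

Step 5
Reactants: 7 1-[2,4-bis(benzyloxy)-6-hydroxyphenyl]-3-[4-(benzyloxy)-3-iodophenyl]propane-1,3-dione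
Product: 8 3'-iodo-5,7,4'-tri-O-benzylapigenin (5,7-bis(benzyloxy)-2-[4-(benzyloxy)-3-iodophenyl]-4H-chromen-4-one)
Conditions: NaOAc, AcOH, 110 °C
Reagents that add atoms: none
Why: Cyclodehydration of an o-hydroxyaryl 1,3-diketone (6-exo-trig attack of the phenol on the aroyl carbonyl followed by loss of water) is the standard flavone closure, and buffered acetic acid is too weak an acid to cleave the peri benzyl ether.

Step 6
Reactants: 8 3'-iodo-5,7,4'-tri-O-benzylapigenin; 9 chloroacetaldehyde dimethyl acetal
Product: 12 3'-(methoxyethynyl)-5,7,4'-tri-O-benzylapigenin, via lithium methoxyacetylide 10 (not isolated), via methoxyethynylzinc chloride 11 (not isolated)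
Conditions: 9, LiNEt2 (3 equiv per 9, from Et2NH and n-BuLi), THF, 0 °C; ZnCl2, 0 °C → rt; 8, Pd(PPh3)4 (5 mol %), THF, rt → 40 °C; pH 8 work-up, basic alumina
Reagents that add atoms: none
Why: Two eliminations and a deprotonation by the amide base turn the chloroacetal into the alkoxyacetylide, and after transmetalation to zinc the Negishi coupling with an aryl iodide on zerovalent palladium is the established route to 1-alkoxy-2-arylalkynes, the flavone carbonyl being inert to the organozinc.

Step 7
Reactants: 12 3'-(methoxyethynyl)-5,7,4'-tri-O-benzylapigenin; 13 3-ethoxycyclobut-2-en-1-one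
Product: 18 3'-(4-ethoxy-2-hydroxy-6-methoxyphenyl)-5,7,4'-tri-O-benzylapigenin, via vinylketene 14 (not isolated), via vinylcyclobutenone 15 (not isolated), via dienylketene 16 (not isolated), via cyclohexadienone 17 (not isolated)
Conditions: 13 (2.5 equiv, in portions), toluene, 110 °C, base-washed sealed tube, Ar
Reagents that add atoms: none
Why: This is a Danheiser benzannulation of a cyclobutenone with an alkoxyalkyne, a thermal cascade of four pericyclic events. Conrotatory four-electron opening of 13 cleaves C4a''–C8a'' and gives vinylketene 14; its ketene carbon (C8a'') is attacked by the aryl-bearing, nucleophilic alkyne carbon of 12 (C8'') and the oxocarbenium carbon (C7'') closes on the ketene α-carbon (C6''), a regiospecific [2+2] cycloaddition that gives 15. Reversible four-electron opening of 15 is drained through dienylketene 16, in which ketene and ethoxyvinyl groups are cis on C6''=C7'', and ring A of unit 2 closes by a thermal disrotatory six-electron electrocyclization that re-makes C4a''–C8a''; tautomerisation of dienone 17 to phenol 18 makes the cascade irreversible. The one selectivity needed is the orientation of the [2+2] step, and the push of the methoxy oxygen through the triple bond secures it, so that the aryl group ends between the new C8a'' hydroxyl and the C7'' methoxy group with OEt on C5''. The sp3 carbon of 15 is racemic and is erased on ring opening, so no stereocentre is created. A methyl ynol ether has no β-hydrogen for retro-ene loss of an alkene and therefore survives the heating, benzyl ethers and the flavone are inert under neutral conditions, and the congested C3'–C8'' bond is already in place as an unhindered sp2–sp bond.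

Step 8
Reactants: 18 3'-(4-ethoxy-2-hydroxy-6-methoxyphenyl)-5,7,4'-tri-O-benzylapigenin
Product: 20 3'-(4-ethoxy-3-formyl-2-hydroxy-6-methoxyphenyl)-5,7,4'-tri-O-benzylapigenin, via salicyl alcohol 19 (not isolated)
Conditions: MgCl2 (anhydrous), Et3N, (CH2O)n, THF, reflux; cold dilute HCl
Reagents that add atoms: paraformaldehyde (as formaldehyde), C=O
Why: Casnati–Skattebøl ortho-formylation delivers formaldehyde inside the magnesium phenoxide chelate, so only the single free ortho carbon C4a'' reacts and not C6'' para to the phenol, a second formaldehyde oxidises 19 by hydride transfer, and no Lewis acid strong enough to attack benzyl ethers is present.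

Step 9
Reactants: 20 3'-(4-ethoxy-3-formyl-2-hydroxy-6-methoxyphenyl)-5,7,4'-tri-O-benzylapigenin; 21 1-(benzyloxy)-4-ethynylbenzene
Product: 23 3'-{4-ethoxy-2-hydroxy-3-[1-hydroxy-3-(4-benzyloxyphenyl)prop-2-yn-1-yl]-6-methoxyphenyl}-5,7,4'-tri-O-benzylapigenin (racemic carbinol), via alkynylmagnesium bromide 22 (not isolated)
Conditions: 21 (2.6 equiv), EtMgBr (2.5 equiv), THF, 0 → 40 °C; then 20, 0 °C → rt; H2O, used crude
Reagents that add atoms: none
Why: 1,2-Addition of an alkynyl Grignard reagent to an unprotected salicylaldehyde, whose magnesium phenoxide chelates and activates the formyl group, is well known, the vinylogous-ester carbonyl of unit 1 is far less electrophilic, and the new carbinol centre forms as a racemate, which does not matter because step 10 removes it.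

Step 10
Reactants: 23 3'-{4-ethoxy-2-hydroxy-3-[1-hydroxy-3-(4-benzyloxyphenyl)prop-2-yn-1-yl]-6-methoxyphenyl}-5,7,4'-tri-O-benzylapigenin
Product: 24 3'-{4-ethoxy-2-hydroxy-3-[3-(4-benzyloxyphenyl)prop-2-ynoyl]-6-methoxyphenyl}-5,7,4'-tri-O-benzylapigenin
Conditions: MnO2 (activated, excess), CH2Cl2, rt
Reagents that add atoms: none
Why: MnO2 oxidation is selective for benzylic and propargylic alcohols and runs under neutral conditions, which avoids ionisation of the electron-rich o-hydroxybenzylic alcohol.

Step 11
Reactants: 24 3'-{4-ethoxy-2-hydroxy-3-[3-(4-benzyloxyphenyl)prop-2-ynoyl]-6-methoxyphenyl}-5,7,4'-tri-O-benzylapigenin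
Product: 25 5,7,4',4'''-tetra-O-benzyl-5''-O-ethyl derivative of the target
Conditions: DMAP (0.2 equiv), DMF, 40 °C
Reagents that add atoms: none
Why: DMAP-catalysed cyclisation of o-hydroxyaryl ynones is a known flavone synthesis in which the nucleophilic catalyst activates the β-carbon C2'', so that the C8a'' oxygen closes the six-membered ring (6-endo-dig overall) and not the 5-exo aurone.

Step 12
Reactants: 25 5,7,4',4'''-tetra-O-benzyl-5''-O-ethyl derivative of the target
Product: 26 target
Conditions: BCl3 (1 M in CH2Cl2, excess), C6HMe5, CH2Cl2, −78 → 0 °C → rt; then H2O/THF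
Reagents that add atoms: none
Why: BCl3 with pentamethylbenzene as cation trap is an established cold debenzylation of aryl benzyl ethers, and on warming the boron chelate between the C4'' carbonyl and the peri C5'' oxygen lets chloride remove the ethyl group by SN2, whereas the unchelated 7''-methyl ether is not activated.

Compound list
1 | methyl 4-hydroxy-3-iodobenzoate | COC(=O)c1ccc(O)c(I)c1 | starting material
2 | methyl 4-(benzyloxy)-3-iodobenzoate | COC(=O)c1ccc(OCc2ccccc2)c(I)c1 | intermediate
3 | 4-(benzyloxy)-3-iodobenzoic acid | OC(=O)c1ccc(OCc2ccccc2)c(I)c1 | intermediate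
4 | 2',4',6'-trihydroxyacetophenone | CC(=O)c1c(O)cc(O)cc1O | starting material
5 | 2',4'-bis(benzyloxy)-6'-hydroxyacetophenone | CC(=O)c1c(O)cc(OCc2ccccc2)cc1OCc1ccccc1 | intermediate
6 | 4-(benzyloxy)-3-iodobenzoyl chloride (not isolated) | ClC(=O)c1ccc(OCc2ccccc2)c(I)c1 | intermediate
7 | 1-[2,4-bis(benzyloxy)-6-hydroxyphenyl]-3-[4-(benzyloxy)-3-iodophenyl]propane-1,3-dione | O=C(CC(=O)c1ccc(OCc2ccccc2)c(I)c1)c1c(O)cc(OCc2ccccc2)cc1OCc1ccccc1 | intermediate
8 | 3'-iodo-5,7,4'-tri-O-benzylapigenin | Ic1cc(-c2cc(=O)c3c(OCc4ccccc4)cc(OCc4ccccc4)cc3o2)ccc1OCc1ccccc1 | intermediate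
9 | chloroacetaldehyde dimethyl acetal | COC(CCl)OC | starting material
10 | lithium methoxyacetylide (not isolated) | [Li]C#COC | intermediate
11 | (methoxyethynyl)zinc chloride (not isolated) | Cl[Zn]C#COC | intermediate
12 | 3'-(methoxyethynyl)-5,7,4'-tri-O-benzylapigenin | COC#Cc1cc(-c2cc(=O)c3c(OCc4ccccc4)cc(OCc4ccccc4)cc3o2)ccc1OCc1ccccc1 | intermediate
13 | 3-ethoxycyclobut-2-en-1-one | CCOC1=CC(=O)C1 | starting material
14 | 3-ethoxybuta-1,3-dien-1-one, the vinylketene (not isolated) | CCOC(=C)C=C=O | intermediate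
15 | 2-aryl-4-(1-ethoxyvinyl)-3-methoxycyclobut-2-en-1-one, aryl = C3' of tri-O-benzylapigenin, racemic (not isolated) | CCOC(=C)C1C(=O)C(=C1OC)c1cc(-c2cc(=O)c3c(OCc4ccccc4)cc(OCc4ccccc4)cc3o2)ccc1OCc1ccccc1 | intermediate
16 | (3E)-2-aryl-5-ethoxy-3-methoxyhexa-1,3,5-trien-1-one, same aryl, the dienylketene (not isolated) | CCOC(=C)/C=C(OC)\C(=C=O)c1cc(-c2cc(=O)c3c(OCc4ccccc4)cc(OCc4ccccc4)cc3o2)ccc1OCc1ccccc1 | intermediate
17 | 2-aryl-5-ethoxy-3-methoxycyclohexa-2,4-dien-1-one, same aryl (not isolated) | CCOC1=CC(OC)=C(C(=O)C1)c1cc(-c2cc(=O)c3c(OCc4ccccc4)cc(OCc4ccccc4)cc3o2)ccc1OCc1ccccc1 | intermediate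
18 | 3'-(4-ethoxy-2-hydroxy-6-methoxyphenyl)-5,7,4'-tri-O-benzylapigenin | COc1cc(OCC)cc(O)c1-c1cc(-c2cc(=O)c3c(OCc4ccccc4)cc(OCc4ccccc4)cc3o2)ccc1OCc1ccccc1 | intermediate
19 | 3'-[4-ethoxy-2-hydroxy-3-(hydroxymethyl)-6-methoxyphenyl]-5,7,4'-tri-O-benzylapigenin, present as its magnesium salt (not isolated) | COc1cc(OCC)c(CO)c(O)c1-c1cc(-c2cc(=O)c3c(OCc4ccccc4)cc(OCc4ccccc4)cc3o2)ccc1OCc1ccccc1 | intermediate
20 | 3'-(4-ethoxy-3-formyl-2-hydroxy-6-methoxyphenyl)-5,7,4'-tri-O-benzylapigenin | COc1cc(OCC)c(C=O)c(O)c1-c1cc(-c2cc(=O)c3c(OCc4ccccc4)cc(OCc4ccccc4)cc3o2)ccc1OCc1ccccc1 | intermediate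
21 | 1-(benzyloxy)-4-ethynylbenzene | C#Cc1ccc(OCc2ccccc2)cc1 | starting material
22 | [(4-benzyloxyphenyl)ethynyl]magnesium bromide (not isolated) | Br[Mg]C#Cc1ccc(OCc2ccccc2)cc1 | intermediate
23 | 3'-{4-ethoxy-2-hydroxy-3-[1-hydroxy-3-(4-benzyloxyphenyl)prop-2-yn-1-yl]-6-methoxyphenyl}-5,7,4'-tri-O-benzylapigenin, racemic | COc1cc(OCC)c(C(O)C#Cc2ccc(OCc3ccccc3)cc2)c(O)c1-c1cc(-c2cc(=O)c3c(OCc4ccccc4)cc(OCc4ccccc4)cc3o2)ccc1OCc1ccccc1 | intermediate
24 | 3'-{4-ethoxy-2-hydroxy-3-[3-(4-benzyloxyphenyl)prop-2-ynoyl]-6-methoxyphenyl}-5,7,4'-tri-O-benzylapigenin | COc1cc(OCC)c(C(=O)C#Cc2ccc(OCc3ccccc3)cc2)c(O)c1-c1cc(-c2cc(=O)c3c(OCc4ccccc4)cc(OCc4ccccc4)cc3o2)ccc1OCc1ccccc1 | intermediate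
25 | 5,7,4',4'''-tetra-O-benzyl-5''-O-ethyl derivative of the target | COc1cc(OCC)c2c(=O)cc(-c3ccc(OCc4ccccc4)cc3)oc2c1-c1cc(-c2cc(=O)c3c(OCc4ccccc4)cc(OCc4ccccc4)cc3o2)ccc1OCc1ccccc1 | intermediate
26 | target | COc1cc(O)c2c(=O)cc(-c3ccc(O)cc3)oc2c1-c1cc(-c2cc(=O)c3c(O)cc(O)cc3o2)ccc1O | target

Total step count: 12. Longest linear sequence: 11 (steps 1, 2 and 4 to 12).

Steps most likely to fail

Step 7.
- Risk: the vinylogous-ester stabilisation of 13 may slow its ring opening.
- Risk: the vinylketene may be used up by self-reaction, or by acylating the product phenol, faster than the ortho-substituted aryl alkyne intercepts it. O-acylation alone would be undone by a brief K2CO3/MeOH methanolysis.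
- Fallback: give up ring construction and join two finished flavones by Suzuki–Miyaura coupling, the established way to 3'–8'' biflavones. The fallback sets out from 8. Miyaura borylation (B2pin2, PdCl2(dppf), KOAc, dioxane, 90 °C) should give 5,7,4'-tri-O-benzylapigenin-3'-boronic acid pinacol ester F1. Commercial genkwanin (apigenin 7-methyl ether) is benzylated on both free hydroxyls (BnBr, K2CO3, DMF, 80 °C) to 5,4'-di-O-benzylgenkwanin F2. Iodination (NIS, CF3CO2H cat., CH2Cl2) should occur at C8, the site favoured by 5-O-alkylated 5,7-dioxygenated flavones, to give 8-iodo-5,4'-di-O-benzylgenkwanin F3. Coupling of F1 with F3 (Pd(PPh3)4, K2CO3, DMF/H2O, 90 °C) should give the 5,7,4',5'',4'''-penta-O-benzyl derivative of the target, F4. Hydrogenolysis (H2, Pd/C, THF/MeOH) comes back to the route at 26.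

Step 12.
- Risk: removal of the peri ethyl group may stay incomplete at temperatures that are safe for the methyl ether.
- Risk: the 7''-methyl group may be lost with help from the neighbouring boron aryloxide on C4'.
- Risk: benzyl cations may attack the electron-rich rings.
- Fallback: separate the two kinds of ether cleavage. From 25, hydrogenolysis (H2, Pd/C, THF/MeOH, rt) removes the four benzyl groups without any Lewis acid and should give the 5''-O-ethyl derivative of the target, F5. The peri ether alone is then cleaved through its aluminium chelate (AlCl3, MeCN, reflux; aq. HCl), a classical 5-selective dealkylation of polyalkoxyflavones. This comes back at 26.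

Step 6.
- Risk: the ynol ether may be protonated and hydrated during coupling, work-up or chromatography.
- Risk: the diethylamine and methoxide left from the acetylide generation may interfere with the zinc reagent.
- Fallback: replace the zinc reagent made in situ by an isolable tin reagent and couple under neutral conditions (Stille coupling). The fallback sets out from 8 and 9. Acetylide 10, made from 9 as before, is quenched with Bu3SnCl to give tributyl(methoxyethynyl)stannane F6, which is distilled free of amine and methoxide. Coupling with 8 (Pd(PPh3)4, toluene, 80 °C) comes back at 12.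

Further compounds
F1 | step 7 | 5,7,4'-tri-O-benzylapigenin-3'-boronic acid pinacol ester | CC1(C)OB(OC1(C)C)c1cc(-c2cc(=O)c3c(OCc4ccccc4)cc(OCc4ccccc4)cc3o2)ccc1OCc1ccccc1
F2 | step 7 | 5,4'-di-O-benzylgenkwanin | COc1cc(OCc2ccccc2)c2c(=O)cc(-c3ccc(OCc4ccccc4)cc3)oc2c1
F3 | step 7 | 8-iodo-5,4'-di-O-benzylgenkwanin | COc1cc(OCc2ccccc2)c2c(=O)cc(-c3ccc(OCc4ccccc4)cc3)oc2c1I
F4 | step 7 | 5,7,4',5'',4'''-penta-O-benzyl derivative of the target | COc1cc(OCc2ccccc2)c2c(=O)cc(-c3ccc(OCc4ccccc4)cc3)oc2c1-c1cc(-c2cc(=O)c3c(OCc4ccccc4)cc(OCc4ccccc4)cc3o2)ccc1OCc1ccccc1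
F5 | step 12 | 5''-O-ethyl derivative of the target | COc1cc(OCC)c2c(=O)cc(-c3ccc(O)cc3)oc2c1-c1cc(-c2cc(=O)c3c(O)cc(O)cc3o2)ccc1O
F6 | step 6 | tributyl(methoxyethynyl)stannane | CCCC[Sn](CCCC)(CCCC)C#COC
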